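One thing should stay unchanged when a flask of D and Q is scaled at fixed equivalents: if the steps that matter each join two dissolved partners, the fractions of the charge depend on charge times time, so a run can be read at another run's matched time (a time normalisation, in the usual term).

| flask | D | Q | remark | time |
|---|---|---|---|---|
| zeta | 0.0050 M | 1.5 equiv | run made earlier |  |
| eta | 0.020 M | 1.5 equiv | run made earlier |  |
| alpha | 0.010 M | 0.75 equiv | run made earlier |  |
| flask | 0.010 M | 1.50 equiv |  | 4.0 d |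

| run | time / d | D / % | Z / % | X / % |
|---|---|---|---|---|
| zeta | 0.333 | 63.6 | 35.4 | 1.1 |
| zeta | 0.625 | 45.9 | 50.4 | 2.6 |
| zeta | 1.04 | 31.8 | 60.0 | 4.1 |
| zeta | 1.25 | 28.2 | 64.4 | 6.7 |
| zeta | 1.67 | 20.8 | 68.1 | 7.3 |
| zeta | 2.08 | 17.6 | 70.4 | 9.3 |
| zeta | 2.50 | 13.6 | 71.4 | 11.3 |
| eta | 0.208 | 38.6 | 56.5 | 3.7 |
| eta | 0.333 | 26.5 | 65.1 | 6.1 |
| eta | 0.417 | 21.0 | 67.9 | 7.6 |
| eta | 0.625 | 14.0 | 71.3 | 10.0 |
| eta | 1.04 | 7.1 | 71.2 | 12.4 |
| eta | 1.67 | 4.2 | 68.3 | 14.1 |
| eta | 2.50 | 3.5 | 66.6 | 15.0 |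
| alpha | 0.208 | 76.1 | 22.7 | 0.7 |
| alpha | 0.333 | 67.2 | 30.6 | 0.8 |
| alpha | 0.625 | 54.8 | 42.6 | 1.2 |
| alpha | 1.25 | 43.2 | 53.2 | 3.6 |
| alpha | 2.50 | 35.1 | 59.1 | 4.1 |

(each reading ± 0.5 percentage points)

- what is said of L includes G
- G is a solid; its amount is given per volume of the solution
- reactions considered so far: D + Q -> Z; Q + J -> L; Q + X -> J; Q <-> E; G <-> L; Q + Z -> X

- D at 4.0 d, in percent of the D charged
- Z at 4.0 d, in percent of the D charged
- X at 4.0 d, in percent of the D charged
- J at 4.0 d, in percent of the D charged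

The zeta run passes this test: its last reading at 2.50 d has a matched time in the eta run of 0.625 d, where eta shows D 14.0% and Z 71.3% against zeta's 13.6% and 71.4%. The matched time of the asked flask, its time multiplied by its D charge over eta's, is 2.00 d, which lies 0.398 of the way between eta's last two readings. Interpolation there gives D 3.92%, Z 67.6% and X 14.5%, so by difference J and L together come to an estimated 14.0%.

The split of that gap is the weak link. Counting Q, with one in Z, two in X, 3 in J and 4 in L, leaves 11.5% of the D charge for L and for Q unused or held as E together. Dividing this evenly, which is a guess, gives my J of 8.26%. The forecast differs here, with D 4%, Z 67.5%, X 14.5% and J 11.5%, calling J “the least certain value”.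

The flask gives D 4.21%, Z 68.2%, X 14.7% and J 7.58%, each forecast value lying within its margin.

    D + Q → Z (k = 14.0 L mol⁻¹ h⁻¹)
    Q + J → L (k = 8.50 L mol⁻¹ h⁻¹)
    Q + X → J (k = 7.50 L mol⁻¹ h⁻¹)
    Q ⇌ E (K = 0.610, k = 5.70 h⁻¹)
    G ⇌ L, rate k5*(cs5 - [L]) while solid is left; crystals form when [L] > cs5 (solubility = 0.290 mM, k = 1.70 h⁻¹)
    Q + Z → X (k = 2.10 L mol⁻¹ h⁻¹)

Left ten times as long, the flask holds Z 66.2%. Read earlier, at 1.67 d, the same flask has a matched time of 0.834 d, between eta's readings of D 14.0% and 7.1%, and it holds D 9.98%.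

(The earlier runs and the new flask are simulated with constants of no real substance.)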